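The 14-membered carbocycle is made by contraction, not by end-to-end closure. The ring array C3(O)–C2–C1–C15=C17 of the target (C3 carbinol, C2 methylene, C1 methine carrying the exocyclic acrylate methylene) is the product pattern of a Claisen rearrangement, so the C1–C2 bond is traced back to an allyl vinyl ether whose oxygen links C3 and C17. Heating the 16-membered cyclic 2-alkoxydiene (C2=C3–O–C17–C15=C1), made by methylenation of the C3/C17 macrolactone, should form C1–C2, close the 14-membered ring, set C1 and reveal the C3 enone and the C15=C17 methylene in one operation. The precursor carries C9, C11 and C12 as silyl ethers and C16 as a PMB ether.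

Key step: step 23

Remark: locants C1–C17 are the cembrane locants of the target and are kept for open-chain intermediates; 4-methoxybenzyl alcohol and ethyl 2-(diethoxyphosphoryl)acrylate are taken as commercial.

Step 1
Reactants: 1 geraniol
Product: 2 (2S,3S)-2,3-epoxygeraniol
Conditions: Ti(OiPr)4 (cat.), L-(+)-diethyl tartrate (cat.), t-BuOOH, 4 Å molecular sieves, CH2Cl2, −20 °C
Reagents that add atoms: tert-butyl hydroperoxide, CC(C)(C)OO
Why: Sharpless asymmetric epoxidation touches only the allylic C11=C12 alkene, and the L-(+)-tartrate ligand should deliver oxygen to the face that gives the (2S,3S)-epoxide, which fixes C12 directly and gives C11 the configuration that step 2 inverts.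

Step 2
Reactants: 2 (2S,3S)-2,3-epoxygeraniol
Product: 4 (2S,3S)-3,7-dimethyl-1-(phenylsulfanyl)oct-6-ene-2,3-diol, via terminal epoxide 3 (not isolated)
Conditions: PhSH (slow addition), 0.5 M aq. NaOH, t-BuOH, 75 °C
Reagents that add atoms: thiophenol, Sc1ccccc1
Why: In this Payne rearrangement with thiolate trapping the C10 alkoxide opens the epoxide at C11 with inversion to give the terminal epoxide 3 in equilibrium, and thiolate should attack its primary C10 much faster than either carbon of the trisubstituted epoxide, so that 4 carries C11 and C12 in the target configuration.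

Step 3
Reactants: 4 (2S,3S)-3,7-dimethyl-1-(phenylsulfanyl)oct-6-ene-2,3-diol
Product: 5 (2S,3S)-1-(benzenesulfonyl)-3,7-dimethyloct-6-ene-2,3-diol
Conditions: (NH4)6Mo7O24·4H2O (cat.), 30% H2O2, EtOH, 0 °C to rt
Reagents that add atoms: hydrogen peroxide, OO
Why: Peroxide oxidation catalysed by (NH4)6Mo7O24 converts a sulfide to the sulfone much faster than it epoxidises an isolated trisubstituted alkene, and the sulfone makes C10 a carbon acid for the fragment union.

Step 4
Reactants: 5 (2S,3S)-1-(benzenesulfonyl)-3,7-dimethyloct-6-ene-2,3-diol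
Product: 6 (2S,3S)-1-(benzenesulfonyl)-3,7-dimethyl-2,3-bis(triethylsilyloxy)oct-6-ene
Conditions: Et3SiOTf, 2,6-lutidine, CH2Cl2, −78 to 0 °C
Reagents that add atoms: triethylsilyl trifluoromethanesulfonate, CC[Si](CC)(CC)OS(=O)(=O)C(F)(F)F
Why: Silyl ether formation with the silyl triflate covers both the hindered secondary C11 hydroxyl and the tertiary C12 hydroxyl with the same group, so that no silyl shift between the two oxygens can matter and both can later be freed together.

Step 5
Reactants: 6 (2S,3S)-1-(benzenesulfonyl)-3,7-dimethyl-2,3-bis(triethylsilyloxy)oct-6-ene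
Product: 7 (4S,5S)-6-(benzenesulfonyl)-4-methyl-4,5-bis(triethylsilyloxy)hexanal
Conditions: O3, CH2Cl2, −78 °C; then PPh3, −78 °C to rt
Reagents that add atoms: ozone, [O-][O+]=O
Why: Ozonolysis with reductive work-up cleaves the only alkene to the C1 aldehyde, and sulfone and silyl ethers are inert to ozone.

Step 6
Reactants: 8 4-methoxybenzyl alcohol; 9 ethyl 2-(diethoxyphosphoryl)acrylate
Product: 10 ethyl 2-(diethoxyphosphoryl)-3-(4-methoxybenzyloxy)propanoate
Conditions: KOtBu (cat.), THF, 0 °C to rt
Reagents that add atoms: none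
Why: Base-catalysed oxa-Michael addition of the benzylic alkoxide to the doubly activated alkene gives the α-substituted phosphonoacetate, whose stereocentre is lost in step 7.

Step 7
Reactants: 7 (4S,5S)-6-(benzenesulfonyl)-4-methyl-4,5-bis(triethylsilyloxy)hexanal; 10 ethyl 2-(diethoxyphosphoryl)-3-(4-methoxybenzyloxy)propanoate
Product: 11 E enoate with the ester carbon (C17) trans to C14 and the PMB-oxymethyl arm (C16) cis to C14
Conditions: NaH, THF, 0 °C; then 7, 0 °C to rt
Reagents that add atoms: none
Why: Horner–Wadsworth–Emmons olefination with an α-branched phosphonoacetate should give mainly the trisubstituted enoate with the ester trans to the chain, and the minor geometric isomer should be separable by chromatography.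

Step 8
Reactants: 11 E enoate
Product: 12 C17 allylic alcohol
Conditions: i-Bu2AlH, CH2Cl2, −78 °C; potassium sodium tartrate work-up
Reagents that add atoms: none
Why: 1,2-Reduction of the conjugated ester with i-Bu2AlH gives the primary allylic alcohol with retention of alkene geometry and leaves sulfone, PMB ether and silyl ethers untouched.

Step 9
Reactants: 12 C17 allylic alcohol
Product: 13 C17 triethylsilyl ether
Conditions: Et3SiCl, imidazole, CH2Cl2, 0 °C
Reagents that add atoms: chlorotriethylsilane, CC[Si](Cl)(CC)CC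
Why: Silyl ether formation removes the only acidic O–H before carbanion chemistry, and a primary allylic TES ether can later be cleaved in the presence of the hindered ones.

Step 10
Reactants: 14 propargyl alcohol
Product: 16 (Z)-2-methyl-3-(tributylstannyl)prop-2-en-1-ol, via alkenylmagnesium chelate 15 (not isolated)
Conditions: MeMgBr, CuI (cat.), THF, −10 °C to rt; then Bu3SnCl, 0 °C to rt; aq. NH4Cl
Reagents that add atoms: methylmagnesium bromide, C[Mg]Br; tributyltin chloride, CCCC[Sn](Cl)(CCCC)CCCC
Why: CuI-catalysed anti carbomagnesiation of the propargylic alkoxide puts the methyl group on the internal carbon and leaves the alkenylmagnesium chelated cis to the CH2O group, so that stannylation with retention fixes the Z geometry of the future C7=C8 alkene.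

Step 11
Reactants: 16 (Z)-2-methyl-3-(tributylstannyl)prop-2-en-1-ol
Product: 17 (Z)-2-methyl-3-(tributylstannyl)prop-2-enal
Conditions: MnO2, CH2Cl2, rt
Reagents that add atoms: none
Why: Allylic oxidation with MnO2 runs under neutral conditions, which should keep the acid-sensitive alkenylstannane and the Z geometry intact.

Step 12
Reactants: 13 C17 triethylsilyl ether; 17 (Z)-2-methyl-3-(tributylstannyl)prop-2-enal
Product: 19 β-hydroxy sulfone (C9 carbinol and C10 sulfone as a diastereomer mixture), via lithiated sulfone 18 (not isolated)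
Conditions: n-BuLi, THF, −78 °C; then 17, −78 °C; aq. NH4Cl
Reagents that add atoms: none
Why: The α-sulfonyl carbanion adds 1,2 to the enal at −78 °C (sulfone carbanion addition, the first half of a Julia coupling), where loss of the β-silyloxy group should be slow, and the uncontrolled centres at C9 and C10 are erased in steps 13 and 14.

Step 13
Reactants: 19 β-hydroxy sulfone
Product: 20 β-keto sulfone
Conditions: Dess–Martin periodinane, NaHCO3, CH2Cl2, 0 °C to rt
Reagents that add atoms: none
Why: Dess–Martin oxidation converts the secondary allylic alcohol to the ketone under buffered, non-basic conditions that should neither isomerise the Z alkene nor cleave the alkenyl–tin bond.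

Step 14
Reactants: 20 β-keto sulfone
Product: 21 Z enone (C9 ketone, C10 methylene)
Conditions: SmI2, THF/MeOH, −78 °C
Reagents that add atoms: none
Why: Reductive desulfonylation with SmI2 cleaves the C10–S bond of the α-sulfonyl ketone through its ketyl, and methanol should protonate the samarium enolate at C10 before it can expel the β-silyloxy group.

Step 15
Reactants: 21 Z enone
Product: 22 (9R) allylic alcohol
Conditions: (S)-2-methyl-CBS-oxazaborolidine, catecholborane, toluene, −78 °C
Reagents that add atoms: none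
Why: In this Corey–Bakshi–Shibata reduction the α-methyl alkenyl group is the large and the C10 methylene the small substituent, so the (S)-oxazaborolidine should deliver hydride to the face that gives the 9R alcohol under reagent control.

Step 16
Reactants: 22 (9R) allylic alcohol
Product: 23 C9 tert-butyldimethylsilyl ether
Conditions: t-BuMe2SiOTf, 2,6-lutidine, CH2Cl2, −78 °C
Reagents that add atoms: tert-butyldimethylsilyl trifluoromethanesulfonate, CC(C)(C)[Si](C)(C)OS(=O)(=O)C(F)(F)F
Why: Silyl ether formation with the silyl triflate covers the hindered secondary allylic alcohol with a group that should outlast the TES ethers in the later selective cleavages.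

Step 17
Reactants: 24 ethyl tiglate
Product: 25 ethyl (E)-4-bromo-2-methylbut-2-enoate
Conditions: N-bromosuccinimide, AIBN (cat.), PhCF3, reflux
Reagents that add atoms: N-bromosuccinimide, O=C1CCC(=O)N1Br
Why: Wohl–Ziegler bromination takes place at the allylic γ-methyl group of the enoate, and the E 4-bromo ester should be separable by distillation from the 2-bromomethyl isomer.

Step 18
Reactants: 23 C9 tert-butyldimethylsilyl ether; 25 ethyl (E)-4-bromo-2-methylbut-2-enoate
Product: 26 ethyl (4E,7Z)-dienoate of the full C3–C17 chain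
Conditions: Pd2(dba)3 (cat.), AsPh3, N-methylpyrrolidone, rt to 40 °C
Reagents that add atoms: none
Why: In this Stille coupling the allylic bromide adds to zerovalent palladium to give an η3-allyl complex of divalent palladium, which should couple with the alkenylstannane at the unsubstituted terminus C6 with retention of both alkene geometries, so that the skipped diene is made without base and only after C9 is no longer a carbonyl group.

Step 19
Reactants: 26 ethyl (4E,7Z)-dienoate
Product: 27 C17 alcohol
Conditions: pyridinium p-toluenesulfonate (cat.), MeOH/CH2Cl2, 0 °C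
Reagents that add atoms: none
Why: Acid-catalysed methanolysis (selective silyl ether cleavage) should remove the unhindered primary allylic TES ether much faster than the secondary TBS ether or the hindered secondary and tertiary TES ethers.

Step 20
Reactants: 27 C17 alcohol
Product: 28 seco acid (C3 acid, C17 hydroxyl)
Conditions: LiOH, THF/MeOH/H2O, 0 °C to rt; then aq. HCl to pH 4 at 0 °C
Reagents that add atoms: lithium hydroxide, [Li+].[OH-]
Why: Saponification of the ethyl ester gives the seco acid, the silyl ethers are stable to aqueous base, and the cold, short exposure should not move the skipped diene into conjugation.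

Step 21
Reactants: 28 seco acid
Product: 30 16-membered macrolactone, via mixed anhydride 29 (not isolated)
Conditions: 2,4,6-trichlorobenzoyl chloride, Et3N, THF, rt; then slow addition to DMAP, toluene, 40 °C (high dilution)
Reagents that add atoms: none
Why: In this Yamaguchi macrolactonization the mixed anhydride 29 is attacked by the only free hydroxyl, the primary allylic C17–OH, which should close the 16-membered ring easily.

Step 22
Reactants: 30 16-membered macrolactone
Product: 31 16-membered cyclic 2-alkoxydiene (enol ether oxygen between C3 and C17)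
Conditions: Cp2Ti(μ-Cl)(μ-CH2)AlMe2, pyridine, THF/toluene, −40 °C to rt; aq. NaOH; filtration through basic Al2O3
Reagents that add atoms: Tebbe reagent Cp2Ti(μ-Cl)(μ-CH2)AlMe2, C[Al-]1(C)C[Ti](C2C=CC=C2)(C2C=CC=C2)[Cl+]1
Why: Tebbe methylenation converts the lactone carbonyl into the enol ether through a titanaoxetane, a reaction known for conjugated esters and lactones, and the molecule holds no other carbonyl group.

Step 23
Reactants: 31 16-membered cyclic 2-alkoxydiene
Product: 32 14-membered C3 enone with the C15=C17 methylene (1S)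
Conditions: degassed toluene, Et3N (trace), BHT (cat.), base-washed sealed tube, 130 °C
Reagents that add atoms: none
Why: This is a Claisen rearrangement in which the allyl vinyl ether C2=C3–O–C17–C15=C1 undergoes a concerted suprafacial [3,3] shift through a six-membered chair-like transition state that forms C1–C2 and breaks O–C17, driven by the new C3=O bond in conjugation with C4=C5. The closest known reaction types are the ring contraction of cyclic enol ethers made from lactones by titanium methylenation and the Claisen contraction of ketene acetals derived from macrolactones. The 14-membered carbocycle closes by contraction inside the 16-membered ring, the bond being made between C1 and C2, which the ether bridge already holds in a 1,6 relation, so no end-to-end cyclisation is needed. C1 is the only new stereocentre, and its sense depends on which face of the E C1=C15 alkene the tethered C2 terminus reaches, which is set by the ring conformation that the C9, C11 and C12 substituents impose; the 1S configuration drawn is the one needed but its preference is not proven. The step needs the [3,3] path to win over hydrolysis or acid-induced isomerisation of the alkoxydiene and over conjugation of the skipped diene, which the base-washed vessel, the trace of amine and the absence of any second allyl vinyl ether array or free hydroxyl should secure.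

Step 24
Reactants: 32 14-membered C3 enone
Product: 33 (3R) allylic alcohol
Conditions: (S)-2-methyl-CBS-oxazaborolidine, catecholborane, toluene, −78 °C
Reagents that add atoms: none
Why: In this Corey–Bakshi–Shibata reduction the α-methyl alkenyl carbon C4 acts as the large and C2 as the small substituent, so the (S)-catalyst should give the 3R alcohol by 1,2-reduction without touching the exocyclic alkene.

Step 25
Reactants: 33 (3R) allylic alcohol
Product: 34 C3 tert-butyldimethylsilyl ether
Conditions: t-BuMe2SiOTf, 2,6-lutidine, CH2Cl2, −78 °C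
Reagents that add atoms: tert-butyldimethylsilyl trifluoromethanesulfonate, CC(C)(C)[Si](C)(C)OS(=O)(=O)C(F)(F)F
Why: Silyl ether formation shields the C3 allylic alcohol from the later MnO2 oxidation and keeps it from forming the six-membered lactone with C16.

Step 26
Reactants: 34 C3 tert-butyldimethylsilyl ether
Product: 35 C16 primary allylic alcohol
Conditions: DDQ, CH2Cl2/pH 7 buffer, 0 °C
Reagents that add atoms: none
Why: Oxidative PMB cleavage with DDQ removes the only benzylic ether under buffered conditions that should leave silyl ethers and the skipped diene untouched.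

Step 27
Reactants: 35 C16 primary allylic alcohol
Product: 36 C16 enal
Conditions: MnO2, CH2Cl2, rt
Reagents that add atoms: none
Why: Allylic oxidation with MnO2 converts the only free hydroxyl into the 2-substituted acrolein while the vicinal C11/C12 oxygens are still silylated.

Step 28
Reactants: 36 C16 enal
Product: 37 enal 11,12-diol
Conditions: HF·pyridine, pyridine, THF, 0 °C
Reagents that add atoms: none
Why: Buffered HF·pyridine (selective silyl ether cleavage) should remove the two TES ethers faster than the two secondary TBS ethers and so free the C11 and C12 hydroxyls only.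

Step 29
Reactants: 37 enal 11,12-diol
Product: 38 enal C11 acetate
Conditions: Ac2O, pyridine, DMAP (cat.), CH2Cl2, 0 °C to rt
Reagents that add atoms: acetic anhydride, CC(=O)OC(C)=O
Why: Selective acylation takes place at the secondary C11–OH because the tertiary C12–OH is far less reactive towards Ac2O under DMAP catalysis.

Step 30
Reactants: 38 enal C11 acetate
Product: 39 C16 acrylic acid
Conditions: NaClO2, NaH2PO4, 2-methyl-2-butene, t-BuOH/H2O, 0 °C to rt
Reagents that add atoms: sodium chlorite, [Na+].[O-]Cl=O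
Why: Pinnick oxidation converts the enal into the acrylic acid under mildly acidic conditions, and 2-methyl-2-butene traps hypochlorous acid before it can add to the ring alkenes.

Step 31
Reactants: 39 C16 acrylic acid
Product: 41 bis-silylated lactone, via mixed anhydride 40 (not isolated)
Conditions: 2,4,6-trichlorobenzoyl chloride, Et3N, THF, rt; then DMAP, toluene, 80 °C
Reagents that add atoms: none
Why: In this Yamaguchi lactonization the mixed anhydride 40 is attacked by the only free hydroxyl, the tertiary C12–OH held 1,4 to C1 on the ring, so that the seven-membered lactone should close by 7-exo-trig acyl substitution on heating with DMAP.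

Step 32
Reactants: 41 bis-silylated lactone
Product: 42 CNP0183491.2 (target)
Conditions: HF·pyridine, THF, 0 °C to rt
Reagents that add atoms: none
Why: Silyl ether cleavage with HF·pyridine removes both secondary TBS ethers under acidic, non-basic conditions, which should avoid acetyl migration from C11 to C9 and alkoxide addition to the α-methylene lactone.

Compound list

1 | geraniol, (E)-3,7-dimethylocta-2,6-dien-1-ol | CC(C)=CCC/C(C)=C/CO | starting material
2 | (2S,3S)-2,3-epoxygeraniol, [(2S,3S)-3-methyl-3-(4-methylpent-3-enyl)oxiran-2-yl]methanol | OC[C@@H]1O[C@@]1(C)CCC=C(C)C | intermediate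
3 | (S)-6-methyl-2-[(R)-oxiran-2-yl]hept-5-en-2-ol, the terminal epoxide formed by Payne rearrangement | C1O[C@H]1[C@@](C)(O)CCC=C(C)C | intermediate
4 | (2S,3S)-3,7-dimethyl-1-(phenylsulfanyl)oct-6-ene-2,3-diol (C10 sulfide; C11 and C12 hydroxyls placed as in the target) | c1ccccc1SC[C@@H](O)[C@@](C)(O)CCC=C(C)C | intermediate
5 | (2S,3S)-1-(benzenesulfonyl)-3,7-dimethyloct-6-ene-2,3-diol | O=S(=O)(c1ccccc1)C[C@@H](O)[C@@](C)(O)CCC=C(C)C | intermediate
6 | (2S,3S)-1-(benzenesulfonyl)-3,7-dimethyl-2,3-bis(triethylsilyloxy)oct-6-ene | O=S(=O)(c1ccccc1)C[C@@H](O[Si](CC)(CC)CC)[C@@](C)(O[Si](CC)(CC)CC)CCC=C(C)C | intermediate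
7 | (4S,5S)-6-(benzenesulfonyl)-4-methyl-4,5-bis(triethylsilyloxy)hexanal (C1 aldehyde of the C10–C14 chain) | O=S(=O)(c1ccccc1)C[C@@H](O[Si](CC)(CC)CC)[C@@](C)(O[Si](CC)(CC)CC)CCC=O | intermediate
8 | 4-methoxybenzyl alcohol | COc1ccc(CO)cc1 | starting material
9 | ethyl 2-(diethoxyphosphoryl)acrylate | C=C(C(=O)OCC)P(=O)(OCC)OCC | starting material
10 | ethyl 2-(diethoxyphosphoryl)-3-(4-methoxybenzyloxy)propanoate (racemic) | CCOC(=O)C(COCc1ccc(OC)cc1)P(=O)(OCC)OCC | intermediate
11 | ethyl (2E,6S,7S)-8-(benzenesulfonyl)-2-[(4-methoxybenzyloxy)methyl]-6-methyl-6,7-bis(triethylsilyloxy)oct-2-enoate (ester carbon = C17, trans to C14; CH2OPMB = C16, cis to C14) | O=S(=O)(c1ccccc1)C[C@@H](O[Si](CC)(CC)CC)[C@@](C)(O[Si](CC)(CC)CC)CC/C=C(/C(=O)OCC)COCc1ccc(OC)cc1 | intermediate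
12 | (6S,7S)-8-(benzenesulfonyl)-2-[(4-methoxybenzyloxy)methyl]-6-methyl-6,7-bis(triethylsilyloxy)oct-2-en-1-ol, hydroxymethyl (C17) trans to C14 and CH2OPMB (C16) cis to C14 (2Z by the sequence rule) | O=S(=O)(c1ccccc1)C[C@@H](O[Si](CC)(CC)CC)[C@@](C)(O[Si](CC)(CC)CC)CC/C=C(/CO)COCc1ccc(OC)cc1 | intermediate
13 | C17 triethylsilyl ether of 12, alkene geometry unchanged (C17 arm trans to C14) | O=S(=O)(c1ccccc1)C[C@@H](O[Si](CC)(CC)CC)[C@@](C)(O[Si](CC)(CC)CC)CC/C=C(/CO[Si](CC)(CC)CC)COCc1ccc(OC)cc1 | intermediate
14 | propargyl alcohol | C#CCO | starting material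
15 | bromomagnesium (Z)-3-(bromomagnesio)-2-methylprop-2-en-1-olate (alkenylmagnesium chelate, Mg on carbon cis to CH2O) | Br[Mg]OC/C(C)=C\[Mg]Br | intermediate
16 | (Z)-2-methyl-3-(tributylstannyl)prop-2-en-1-ol | OC/C(C)=C\[Sn](CCCC)(CCCC)CCCC | intermediate
17 | (Z)-2-methyl-3-(tributylstannyl)prop-2-enal | O=C/C(C)=C\[Sn](CCCC)(CCCC)CCCC | intermediate
18 | C10-lithio derivative of sulfone 13 | [Li]C(S(=O)(=O)c1ccccc1)[C@@H](O[Si](CC)(CC)CC)[C@@](C)(O[Si](CC)(CC)CC)CC/C=C(/CO[Si](CC)(CC)CC)COCc1ccc(OC)cc1 | intermediate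
19 | β-hydroxy sulfone of the C7–C17 chain: Bu3Sn on C7, Z C7=C8, OH on C9 and PhSO2 on C10 (both centres unassigned), C11 and C12 OTES as in 13, C1=C15 with the C17 OTES arm trans and the C16 OPMB arm cis to C14 | CCCC[Sn](CCCC)(CCCC)/C=C(/C)C(O)C(S(=O)(=O)c1ccccc1)[C@@H](O[Si](CC)(CC)CC)[C@@](C)(O[Si](CC)(CC)CC)CC/C=C(/CO[Si](CC)(CC)CC)COCc1ccc(OC)cc1 | intermediate
20 | β-keto sulfone: C9 ketone of 19 (C10 unassigned) | CCCC[Sn](CCCC)(CCCC)/C=C(/C)C(=O)C(S(=O)(=O)c1ccccc1)[C@@H](O[Si](CC)(CC)CC)[C@@](C)(O[Si](CC)(CC)CC)CC/C=C(/CO[Si](CC)(CC)CC)COCc1ccc(OC)cc1 | intermediate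
21 | Z enone: C9 ketone, C10 methylene, (11R,12S)-bis-OTES, Bu3Sn on C7, other groups as in 19 | CCCC[Sn](CCCC)(CCCC)/C=C(/C)C(=O)C[C@@H](O[Si](CC)(CC)CC)[C@@](C)(O[Si](CC)(CC)CC)CC/C=C(/CO[Si](CC)(CC)CC)COCc1ccc(OC)cc1 | intermediate
22 | (9R,11R,12S) allylic alcohol: C9 OH, otherwise as 21 | CCCC[Sn](CCCC)(CCCC)/C=C(/C)[C@H](O)C[C@@H](O[Si](CC)(CC)CC)[C@@](C)(O[Si](CC)(CC)CC)CC/C=C(/CO[Si](CC)(CC)CC)COCc1ccc(OC)cc1 | intermediate
23 | C9 tert-butyldimethylsilyl ether of 22 | CCCC[Sn](CCCC)(CCCC)/C=C(/C)[C@H](O[Si](C)(C)C(C)(C)C)C[C@@H](O[Si](CC)(CC)CC)[C@@](C)(O[Si](CC)(CC)CC)CC/C=C(/CO[Si](CC)(CC)CC)COCc1ccc(OC)cc1 | intermediate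
24 | ethyl tiglate, ethyl (E)-2-methylbut-2-enoate | C/C=C(\C)C(=O)OCC | starting material
25 | ethyl (E)-4-bromo-2-methylbut-2-enoate | CCOC(=O)/C(C)=C/CBr | intermediate
26 | ethyl ester of the C3–C17 seco chain: C4=C5 E, C7=C8 Z, (9R) OTBS, (11R,12S) bis-OTES, C1=C15 with C17 OTES arm trans and C16 OPMB arm cis to C14 | CCOC(=O)/C(C)=C/C/C=C(/C)[C@H](O[Si](C)(C)C(C)(C)C)C[C@@H](O[Si](CC)(CC)CC)[C@@](C)(O[Si](CC)(CC)CC)CC/C=C(/CO[Si](CC)(CC)CC)COCc1ccc(OC)cc1 | intermediate
27 | C17 alcohol of 26 (primary TES removed) | CCOC(=O)/C(C)=C/C/C=C(/C)[C@H](O[Si](C)(C)C(C)(C)C)C[C@@H](O[Si](CC)(CC)CC)[C@@](C)(O[Si](CC)(CC)CC)CC/C=C(/CO)COCc1ccc(OC)cc1 | intermediate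
28 | seco acid: C3 carboxylic acid and C17 hydroxyl, otherwise as 27 | OC(=O)/C(C)=C/C/C=C(/C)[C@H](O[Si](C)(C)C(C)(C)C)C[C@@H](O[Si](CC)(CC)CC)[C@@](C)(O[Si](CC)(CC)CC)CC/C=C(/CO)COCc1ccc(OC)cc1 | intermediate
29 | mixed anhydride of 28 with 2,4,6-trichlorobenzoic acid | Clc1cc(Cl)c(C(=O)OC(=O)/C(C)=C/C/C=C(/C)[C@H](O[Si](C)(C)C(C)(C)C)C[C@@H](O[Si](CC)(CC)CC)[C@@](C)(O[Si](CC)(CC)CC)CC/C=C(/CO)COCc2ccc(OC)cc2)c(Cl)c1 | intermediate
30 | 16-membered macrolactone (ring: C3 carbonyl, C4–C14, C1, C15, C17, O); C4=C5 E, C7=C8 Z, C1=C15 E; (9R) OTBS, (11R,12S) bis-OTES; CH2OPMB (C16) on C15 | O=C1/C(C)=C/C/C=C(/C)[C@H](O[Si](C)(C)C(C)(C)C)C[C@@H](O[Si](CC)(CC)CC)[C@@](C)(O[Si](CC)(CC)CC)CC/C=C(/CO1)COCc2ccc(OC)cc2 | intermediate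
31 | 16-membered cyclic 2-alkoxydiene: C3 carbonyl of 30 replaced by C3=C2H2, enol ether oxygen between C3 and C17 | C=C1/C(C)=C/C/C=C(/C)[C@H](O[Si](C)(C)C(C)(C)C)C[C@@H](O[Si](CC)(CC)CC)[C@@](C)(O[Si](CC)(CC)CC)CC/C=C(/CO1)COCc2ccc(OC)cc2 | intermediate
32 | 14-membered carbocyclic enone: C3 ketone, C4=C5 E, C7=C8 Z, (1S) with 3-(4-methoxybenzyloxy)prop-1-en-2-yl on C1 (C15=C17 methylene, C16 OPMB), (9R) OTBS, (11R,12S) bis-OTES | C=C(COCc2ccc(OC)cc2)[C@@H]1CC(=O)/C(C)=C/C/C=C(/C)[C@H](O[Si](C)(C)C(C)(C)C)C[C@@H](O[Si](CC)(CC)CC)[C@@](C)(O[Si](CC)(CC)CC)CC1 | intermediate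
33 | (1S,3R,9R,11R,12S) allylic alcohol: C3 OH, otherwise as 32 | C=C(COCc2ccc(OC)cc2)[C@@H]1C[C@@H](O)/C(C)=C/C/C=C(/C)[C@H](O[Si](C)(C)C(C)(C)C)C[C@@H](O[Si](CC)(CC)CC)[C@@](C)(O[Si](CC)(CC)CC)CC1 | intermediate
34 | C3 tert-butyldimethylsilyl ether of 33 | C=C(COCc2ccc(OC)cc2)[C@@H]1C[C@@H](O[Si](C)(C)C(C)(C)C)/C(C)=C/C/C=C(/C)[C@H](O[Si](C)(C)C(C)(C)C)C[C@@H](O[Si](CC)(CC)CC)[C@@](C)(O[Si](CC)(CC)CC)CC1 | intermediate
35 | C16 primary allylic alcohol (PMB removed): 3-hydroxyprop-1-en-2-yl on C1, C3 and C9 OTBS, C11 and C12 OTES | C=C(CO)[C@@H]1C[C@@H](O[Si](C)(C)C(C)(C)C)/C(C)=C/C/C=C(/C)[C@H](O[Si](C)(C)C(C)(C)C)C[C@@H](O[Si](CC)(CC)CC)[C@@](C)(O[Si](CC)(CC)CC)CC1 | intermediate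
36 | C16 enal: 3-oxoprop-1-en-2-yl on C1, silyl ethers as in 35 | C=C(C=O)[C@@H]1C[C@@H](O[Si](C)(C)C(C)(C)C)/C(C)=C/C/C=C(/C)[C@H](O[Si](C)(C)C(C)(C)C)C[C@@H](O[Si](CC)(CC)CC)[C@@](C)(O[Si](CC)(CC)CC)CC1 | intermediate
37 | enal with free (11R) and (12S) hydroxyls, C3 and C9 OTBS | C=C(C=O)[C@@H]1C[C@@H](O[Si](C)(C)C(C)(C)C)/C(C)=C/C/C=C(/C)[C@H](O[Si](C)(C)C(C)(C)C)C[C@@H](O)[C@@](C)(O)CC1 | intermediate
38 | enal C11 acetate with free tertiary C12 hydroxyl | C=C(C=O)[C@@H]1C[C@@H](O[Si](C)(C)C(C)(C)C)/C(C)=C/C/C=C(/C)[C@H](O[Si](C)(C)C(C)(C)C)C[C@@H](OC(C)=O)[C@@](C)(O)CC1 | intermediate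
39 | C16 acrylic acid (2-substituted prop-2-enoic acid on C1), C11 OAc, C12 OH, C3 and C9 OTBS | C=C(C(=O)O)[C@@H]1C[C@@H](O[Si](C)(C)C(C)(C)C)/C(C)=C/C/C=C(/C)[C@H](O[Si](C)(C)C(C)(C)C)C[C@@H](OC(C)=O)[C@@](C)(O)CC1 | intermediate
40 | mixed anhydride of 39 with 2,4,6-trichlorobenzoic acid | C=C(C(=O)OC(=O)c2c(Cl)cc(Cl)cc2Cl)[C@@H]1C[C@@H](O[Si](C)(C)C(C)(C)C)/C(C)=C/C/C=C(/C)[C@H](O[Si](C)(C)C(C)(C)C)C[C@@H](OC(C)=O)[C@@](C)(O)CC1 | intermediate
41 | 3,9-bis-O-TBS ether of the target (seven-membered α-methylene lactone closed onto C12, C11 OAc) | C=C1C(=O)O[C@@]2(C)CC[C@H]1C[C@@H](O[Si](C)(C)C(C)(C)C)/C(C)=C/C/C=C(/C)[C@H](O[Si](C)(C)C(C)(C)C)C[C@H]2OC(C)=O | intermediate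
42 | CNP0183491.2: (1S,3R,9R,11R,12S) cembranolide with C4=C5 E, C7=C8 Z, C3 and C9 hydroxyls, C11 acetate and the α-methylene seven-membered lactone C16(=O)–O–C12 | C=C1C(=O)O[C@@]2(C)CC[C@H]1C[C@@H](O)/C(C)=C/C/C=C(/C)[C@H](O)C[C@H]2OC(C)=O | target

Total step count: 32. Longest linear sequence: 28 steps (geraniol to the target through steps 1–5, 7–9, 12–16 and 18–32).

Steps most likely to fail

Step 23. The sigmatropic shift may go through the other face of C1 (inverted or poor facial selectivity), or acid-induced hydrolysis of the alkoxydiene may outrun it. The fallback changes the geometry of the allyl unit by putting the other oxymethyl arm of C15 into the ring. It sets out from 26: DDQ removes the PMB group and gives the C16 alcohol F1, LiOH gives the seco acid F2, and activation with 2,4,6-trichlorobenzoyl chloride gives the mixed anhydride F3, which closes through the C16 oxygen to the isomeric macrolactone F4, whose ring oxygen arm is cis to C14. Methylenation with Cp2Ti(μ-Cl)(μ-CH2)AlMe2 gives the cyclic enol ether F5, and heating gives the ketone F6. F6 has the constitution of 32 with TES in place of PMB, because after the shift one arm of C15 is the methylene and the other the oxymethyl group, whichever arm was in the ring. Reduction with the (S)-oxazaborolidine and catecholborane gives the alcohol F7, and silylation gives the TBS ether F8. Methanolysis with pyridinium p-toluenesulfonate then removes the primary TES ether, and the route is rejoined at 35.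

Step 31. Acylation of the hindered tertiary C12 hydroxyl may be slower than oligomerisation or decomposition of the activated acrylic acid. The fallback makes the lactone at the aldehyde oxidation state and never forms the free acid. It sets out from 38: a triazolium-derived N-heterocyclic carbene with DBU and MnO2 should oxidise the enal to an acyl azolium, which the C12 hydroxyl traps intramolecularly (oxidative lactonization). This fallback makes no new isolated compound (F0) and rejoins the route at 41.

Step 2. Thiolate may open the trisubstituted epoxide directly, or hydroxide may intercept the terminal epoxide, before the alkoxide relay and the sulfur attack at C10 are complete (loss of regiocontrol). The fallback brings in sulfur by direct displacement and makes the diol by acid hydrolysis with inversion at the tertiary carbon, which calls for the enantiomeric epoxide. It sets out from 1: Sharpless epoxidation with Ti(OiPr)4 and D-(−)-diethyl tartrate gives (2R,3R)-2,3-epoxygeraniol F9, tosylation gives the tosylate F10, and sodium benzenesulfinate in DMF displaces the tosylate at C10 to give the epoxy sulfone F11. Aqueous HClO4 in THF then opens the epoxide at the tertiary C12 with inversion and leaves the C11 oxygen in place. The route is rejoined at 5, and step 3 is no longer needed.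

Further compounds

F1 | step 23 | C16 alcohol from 26: ethyl ester of the C3–C17 chain with free CH2OH cis to C14 and the C17 OTES arm trans to C14 | CCOC(=O)/C(C)=C/C/C=C(/C)[C@H](O[Si](C)(C)C(C)(C)C)C[C@@H](O[Si](CC)(CC)CC)[C@@](C)(O[Si](CC)(CC)CC)CC/C=C(/CO[Si](CC)(CC)CC)CO
F2 | step 23 | seco acid of F1 (C3 acid, C16 hydroxyl) | OC(=O)/C(C)=C/C/C=C(/C)[C@H](O[Si](C)(C)C(C)(C)C)C[C@@H](O[Si](CC)(CC)CC)[C@@](C)(O[Si](CC)(CC)CC)CC/C=C(/CO[Si](CC)(CC)CC)CO
F3 | step 23 | mixed anhydride of F2 with 2,4,6-trichlorobenzoic acid | Clc1cc(Cl)c(C(=O)OC(=O)/C(C)=C/C/C=C(/C)[C@H](O[Si](C)(C)C(C)(C)C)C[C@@H](O[Si](CC)(CC)CC)[C@@](C)(O[Si](CC)(CC)CC)CC/C=C(/CO[Si](CC)(CC)CC)CO)c(Cl)c1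
F4 | step 23 | isomeric 16-membered macrolactone closed through the C16 oxygen (ring oxygen arm cis to C14, exocyclic CH2OTES trans to C14) | O=C1/C(C)=C/C/C=C(/C)[C@H](O[Si](C)(C)C(C)(C)C)C[C@@H](O[Si](CC)(CC)CC)[C@@](C)(O[Si](CC)(CC)CC)CC/C=C(/CO[Si](CC)(CC)CC)CO1
F5 | step 23 | cyclic 2-alkoxydiene from F4 | C=C1/C(C)=C/C/C=C(/C)[C@H](O[Si](C)(C)C(C)(C)C)C[C@@H](O[Si](CC)(CC)CC)[C@@](C)(O[Si](CC)(CC)CC)CC/C=C(/CO[Si](CC)(CC)CC)CO1
F6 | step 23 | 14-membered C3 enone (1S) with 3-(triethylsilyloxy)prop-1-en-2-yl on C1 | C=C(CO[Si](CC)(CC)CC)[C@@H]1CC(=O)/C(C)=C/C/C=C(/C)[C@H](O[Si](C)(C)C(C)(C)C)C[C@@H](O[Si](CC)(CC)CC)[C@@](C)(O[Si](CC)(CC)CC)CC1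
F7 | step 23 | (3R) alcohol from F6 | C=C(CO[Si](CC)(CC)CC)[C@@H]1C[C@@H](O)/C(C)=C/C/C=C(/C)[C@H](O[Si](C)(C)C(C)(C)C)C[C@@H](O[Si](CC)(CC)CC)[C@@](C)(O[Si](CC)(CC)CC)CC1
F8 | step 23 | C3 tert-butyldimethylsilyl ether of F7 | C=C(CO[Si](CC)(CC)CC)[C@@H]1C[C@@H](O[Si](C)(C)C(C)(C)C)/C(C)=C/C/C=C(/C)[C@H](O[Si](C)(C)C(C)(C)C)C[C@@H](O[Si](CC)(CC)CC)[C@@](C)(O[Si](CC)(CC)CC)CC1
F0 | step 31 | none | none
F9 | step 2 | (2R,3R)-2,3-epoxygeraniol | OC[C@H]1O[C@]1(C)CCC=C(C)C
F10 | step 2 | (2R,3R)-2,3-epoxygeranyl 4-methylbenzenesulfonate | Cc1ccc(cc1)S(=O)(=O)OC[C@H]1O[C@]1(C)CCC=C(C)C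
F11 | step 2 | (2S,3R)-2-[(benzenesulfonyl)methyl]-3-methyl-3-(4-methylpent-3-enyl)oxirane | O=S(=O)(c1ccccc1)C[C@H]1O[C@]1(C)CCC=C(C)C
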